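The plan rests on cutting the C2–C3 bond of ring C. In the target, C2 is bound to O1 and to the electron-rich ring B. Opened up, it is the CH2 of an O1 benzyl ether whose two enantiotopic C–H bonds are unusually hydridic. A chiral dirhodium carbenoid raised at C3 from a ring A diazomethyl ketone inserts into one of them, which in one operation forms C2–C3, closes ring C and sets C2. The precursor is the tris-TBS-protected 2-benzyloxy-4,6-dioxy-5-prenylphenyl diazomethyl ketone; its ring A pattern comes from a Claisen–Cope relay. Enol silane oxidation then places the C3 hydroxyl trans to the aryl group, and amine-buffered HF frees the phenols.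

Key step: step 8

Remark: TBS = tert-butyldimethylsilyl, TMS = trimethylsilyl, prenyl = 3-methylbut-2-enyl. Flavonoid numbering (O1, C2, C3, C4, C4a, C5 to C8, C8a, ring B primed) is used for the bicyclic compounds and for the atoms that become them.
Remark: the descriptor at C2 changes from S (flavanone) to R (3-oxygenated compounds) without any change of geometry, because C3 outranks the aryl carbon once it carries oxygen.
Assumption: whichever enantiomer of Rh2(PTTL)4 delivers the 2S flavanone is taken in step 8.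

Step 1
Reactants: 1 2,4,6-trihydroxyacetophenone
Product: 2 1-[2-hydroxy-4,6-bis(tert-butyldimethylsilyloxy)phenyl]ethanone
Conditions: TBSCl (2.1 equiv), imidazole, DMF, 0 °C to rt
Reagents that add atoms: tert-butyldimethylsilyl chloride, CC(C)(C)[Si](C)(C)Cl
Why: Phenol silylation with chlorosilane and imidazole: the para hydroxyl and one of the two equivalent ortho hydroxyls react, while the last hydroxyl is locked in a strong hydrogen bond to the acetyl oxygen and stays free at two equivalents of chlorosilane.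

Step 2
Reactants: 2 1-[2-hydroxy-4,6-bis(tert-butyldimethylsilyloxy)phenyl]ethanone; 3 3-methylbut-2-en-1-ol (prenol)
Product: 4 1-[2-(3-methylbut-2-enyloxy)-4,6-bis(tert-butyldimethylsilyloxy)phenyl]ethanone
Conditions: PPh3, DIAD, THF, 0 °C to rt
Reagents that add atoms: none
Why: Mitsunobu etherification alkylates the chelated phenol at oxygen with the primary allylic alcohol under neutral conditions, so the base-labile aryl silyl ethers are not endangered.

Step 3
Reactants: 4 1-[2-(3-methylbut-2-enyloxy)-4,6-bis(tert-butyldimethylsilyloxy)phenyl]ethanone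
Product: 7 1-[2-hydroxy-4,6-bis(tert-butyldimethylsilyloxy)-5-(3-methylbut-2-enyl)phenyl]ethanone, via ortho-dienone 5 (not isolated), via para-dienone 6 (not isolated)
Conditions: PhNEt2, 200 °C, Ar
Reagents that add atoms: none
Why: Tandem aromatic Claisen–Cope (para-Claisen) rearrangement, a behaviour known for 2-prenyloxy-4,6-dialkoxyacetophenones: the first [3,3] shift gives a crowded reverse-prenyl dienone, a second [3,3] shift carries the allyl unit to the para carbon between the two silyloxy groups, and enolisation gives the phenol with a linear prenyl group, so the ring A pattern is fixed by pericyclic topology and not by a selective protection.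

Step 4
Reactants: 8 vanillin (4-hydroxy-3-methoxybenzaldehyde)
Product: 9 4-(tert-butyldimethylsilyloxy)-3-methoxybenzaldehyde
Conditions: TBSCl, imidazole, CH2Cl2, rt
Reagents that add atoms: tert-butyldimethylsilyl chloride, CC(C)(C)[Si](C)(C)Cl
Why: Routine phenol silylation of the only hydroxyl group present.

Step 5
Reactants: 9 4-(tert-butyldimethylsilyloxy)-3-methoxybenzaldehyde
Product: 10 [4-(tert-butyldimethylsilyloxy)-3-methoxyphenyl]methanol
Conditions: NaBH4, MeOH–THF, 0 °C
Reagents that add atoms: none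
Why: Borohydride reduction of the aromatic aldehyde, run cold and briefly so that the aryl silyl ether is left alone.

Step 6
Reactants: 7 1-[2-hydroxy-4,6-bis(tert-butyldimethylsilyloxy)-5-(3-methylbut-2-enyl)phenyl]ethanone; 10 [4-(tert-butyldimethylsilyloxy)-3-methoxyphenyl]methanol
Product: 11 1-{2-[4-(tert-butyldimethylsilyloxy)-3-methoxybenzyloxy]-4,6-bis(tert-butyldimethylsilyloxy)-5-(3-methylbut-2-enyl)phenyl}ethanone
Conditions: PPh3, DIAD, toluene–THF, 0 °C to rt
Reagents that add atoms: none
Why: A second Mitsunobu etherification joins the only free phenol (the future O1) to the benzylic alcohol, which avoids both the unstable 4-silyloxybenzyl halide and the carbonate base that would strip or scramble aryl silyl ethers.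

Step 7
Reactants: 11 1-{2-[4-(tert-butyldimethylsilyloxy)-3-methoxybenzyloxy]-4,6-bis(tert-butyldimethylsilyloxy)-5-(3-methylbut-2-enyl)phenyl}ethanone
Product: 13 2-diazo-1-{2-[4-(tert-butyldimethylsilyloxy)-3-methoxybenzyloxy]-4,6-bis(tert-butyldimethylsilyloxy)-5-(3-methylbut-2-enyl)phenyl}ethanone, via trifluoroacetyl diketone 12 (not isolated)
Conditions: LiN(SiMe3)2, THF, −78 °C; CF3CO2CH2CF3, −78 °C, 10 min; cold 5% aq HCl work-up; then p-ABSA, Et3N, H2O (1 equiv), MeCN, rt
Reagents that add atoms: 2,2,2-trifluoroethyl trifluoroacetate, O=C(OCC(F)(F)F)C(F)(F)F (trifluoroacetyl group of 12 only); 4-acetamidobenzenesulfonyl azide (p-ABSA), CC(=O)Nc1ccc(cc1)S(=O)(=O)N=[N+]=[N-] (the two diazo nitrogens of 13)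
Why: Detrifluoroacetylative variant of the Regitz diazo transfer: the kinetic lithium enolate of the methyl ketone is C-acylated within minutes at −78 °C, before the O5 silyl group can migrate, and the activated diketone takes the diazo group from the sulfonyl azide while the trifluoroacetyl group leaves as the N-sulfonyl amide.

Step 8
Reactants: 13 2-diazo-1-{2-[4-(tert-butyldimethylsilyloxy)-3-methoxybenzyloxy]-4,6-bis(tert-butyldimethylsilyloxy)-5-(3-methylbut-2-enyl)phenyl}ethanone
Product: 14 (2S)-5,7-bis(tert-butyldimethylsilyloxy)-2-[4-(tert-butyldimethylsilyloxy)-3-methoxyphenyl]-6-(3-methylbut-2-enyl)-2,3-dihydrochromen-4-one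
Conditions: Rh2(PTTL)4 (dirhodium tetrakis[N-phthaloyl-tert-leucinate], 2 mol %, antipode giving the 2S flavanone), 4 Å MS, toluene, 0 °C, 13 added by syringe pump over several hours at high dilution
Reagents that add atoms: none
Why: The lantern complex of divalent rhodium binds the diazo carbon of 13, expels N2 and leaves an electrophilic carbenoid at C3, which meets a benzylic C–H bond of the O1–CH2 group in a concerted but asynchronous three-centre transition state, with hydride-like transfer to C3 and simultaneous C2–C3 bonding. The closest known reaction type is the intramolecular C–H insertion of ortho-alkoxyaryl diazoketones to 2-substituted chroman-4-ones under chiral dirhodium carboxylates. Ring C closes by 1,6-insertion through the six-membered array C3–C4–C4a–C8a–O1–C2, because the normally preferred 1,5-position is O1, which has no hydrogen. C2 is the only new stereocentre and is set by the catalyst alone: the phthalimido walls around the carbenoid allow ring B to point outward in only one of the two diastereomeric approaches, so one enantiotopic hydrogen is selected. Insertion must outrun attack of O1 on the carbenoid followed by a 1,2-benzyl shift, and three substrate features favour this: the low basicity of O1 (an aryl ether conjugated into the acyl-bearing ring A), the double activation of the C–H bond (alpha to O1 and benzylic to a ring with 4-silyloxy and 3-methoxy donors), and the bulky O5 silyl ether, which twists the acyl group out of the ring A plane that a five-membered ylide requires. No other site competes, since O5 and O7 carry no alpha C–H bond, the prenyl alkene sits meta to the acyl carbon and cannot reach C3 within the molecule, and slow addition at high dilution suppresses bimolecular cyclopropanation and carbene dimerisation.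

Step 9
Reactants: 14 (2S)-5,7-bis(tert-butyldimethylsilyloxy)-2-[4-(tert-butyldimethylsilyloxy)-3-methoxyphenyl]-6-(3-methylbut-2-enyl)-2,3-dihydrochromen-4-one
Product: 15 (2S)-5,7-bis(tert-butyldimethylsilyloxy)-2-[4-(tert-butyldimethylsilyloxy)-3-methoxyphenyl]-6-(3-methylbut-2-enyl)-4-(trimethylsilyloxy)-2H-chromene
Conditions: TMSCl (present from the start), LiN(i-Pr)2, THF, −78 °C; pH 7 buffer work-up
Reagents that add atoms: trimethylsilyl chloride, C[Si](C)(C)Cl
Why: Kinetic enolisation at C3 with in situ silyl quench, a method known to turn flavanones into their enol silanes: O-silylation of the enolate outruns E1cB expulsion of the O1 phenoxide, so ring C stays closed and C2 keeps its configuration.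

Step 10
Reactants: 15 (2S)-5,7-bis(tert-butyldimethylsilyloxy)-2-[4-(tert-butyldimethylsilyloxy)-3-methoxyphenyl]-6-(3-methylbut-2-enyl)-4-(trimethylsilyloxy)-2H-chromene
Product: 17 (2R,3R)-3-hydroxy-5,7-bis(tert-butyldimethylsilyloxy)-2-[4-(tert-butyldimethylsilyloxy)-3-methoxyphenyl]-6-(3-methylbut-2-enyl)-2,3-dihydrochromen-4-one, via silyloxy epoxide 16 (not isolated)
Conditions: dimethyldioxirane (1.0 equiv), acetone–CH2Cl2, −78 °C; then 10% aq citric acid, THF, 0 °C
Reagents that add atoms: dimethyldioxirane, CC1(C)OO1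
Why: Rubottom oxidation: the C3=C4 enol silane, raised in energy by its silyloxy and ring A donors, should take oxygen from one equivalent of the neutral dioxirane at −78 °C well before the prenyl alkene does, the reagent approaches the 2H-chromene face opposite the C2 aryl group so the new C3–O bond is trans to it (3R), and mild acid collapses the silyloxy epoxide to the hydroxy ketone, whose diequatorial trans form is also the thermodynamic one.

Step 11
Reactants: 17 (2R,3R)-3-hydroxy-5,7-bis(tert-butyldimethylsilyloxy)-2-[4-(tert-butyldimethylsilyloxy)-3-methoxyphenyl]-6-(3-methylbut-2-enyl)-2,3-dihydrochromen-4-one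
Product: 18 (2R,3R)-3,5,7-trihydroxy-2-(4-hydroxy-3-methoxyphenyl)-6-(3-methylbut-2-enyl)-2,3-dihydrochromen-4-one
Conditions: Et3N·3HF, THF, 0 °C to rt
Reagents that add atoms: none
Why: Fluoride-driven cleavage of the three aryl silyl ethers in a slightly acidic medium: no phenoxide builds up, so ring opening with epimerisation at C2 or C3 and air oxidation to the flavonol are avoided, and the acidity is too low to cyclise the prenyl group onto O5 or O7.

Compound list
1 | 2,4,6-trihydroxyacetophenone | CC(=O)c1c(O)cc(O)cc1O | starting material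
2 | 1-[2-hydroxy-4,6-bis(tert-butyldimethylsilyloxy)phenyl]ethanone | CC(=O)c1c(O)cc(O[Si](C)(C)C(C)(C)C)cc1O[Si](C)(C)C(C)(C)C | intermediate
3 | 3-methylbut-2-en-1-ol (prenol) | CC(C)=CCO | starting material
4 | 1-[2-(3-methylbut-2-enyloxy)-4,6-bis(tert-butyldimethylsilyloxy)phenyl]ethanone | CC(=O)c1c(OCC=C(C)C)cc(O[Si](C)(C)C(C)(C)C)cc1O[Si](C)(C)C(C)(C)C | intermediate
5 | 2-acetyl-3,5-bis(tert-butyldimethylsilyloxy)-6-(2-methylbut-3-en-2-yl)cyclohexa-2,4-dien-1-one (ortho-dienone, racemic, not isolated) | CC(=O)C1=C(O[Si](C)(C)C(C)(C)C)C=C(O[Si](C)(C)C(C)(C)C)C(C(C)(C)C=C)C1=O | intermediate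
6 | 2-acetyl-3,5-bis(tert-butyldimethylsilyloxy)-4-(3-methylbut-2-enyl)cyclohexa-2,5-dien-1-one (para-dienone, racemic, not isolated) | CC(=O)C1=C(O[Si](C)(C)C(C)(C)C)C(CC=C(C)C)C(O[Si](C)(C)C(C)(C)C)=CC1=O | intermediate
7 | 1-[2-hydroxy-4,6-bis(tert-butyldimethylsilyloxy)-5-(3-methylbut-2-enyl)phenyl]ethanone (prenyl between the two silyloxy groups, free OH para to it) | CC(=O)c1c(O)cc(O[Si](C)(C)C(C)(C)C)c(CC=C(C)C)c1O[Si](C)(C)C(C)(C)C | intermediate
8 | vanillin | COc1cc(C=O)ccc1O | starting material
9 | 4-(tert-butyldimethylsilyloxy)-3-methoxybenzaldehyde | COc1cc(C=O)ccc1O[Si](C)(C)C(C)(C)C | intermediate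
10 | [4-(tert-butyldimethylsilyloxy)-3-methoxyphenyl]methanol | COc1cc(CO)ccc1O[Si](C)(C)C(C)(C)C | intermediate
11 | 1-{2-[4-(tert-butyldimethylsilyloxy)-3-methoxybenzyloxy]-4,6-bis(tert-butyldimethylsilyloxy)-5-(3-methylbut-2-enyl)phenyl}ethanone | CC(=O)c1c(OCc2ccc(O[Si](C)(C)C(C)(C)C)c(OC)c2)cc(O[Si](C)(C)C(C)(C)C)c(CC=C(C)C)c1O[Si](C)(C)C(C)(C)C | intermediate
12 | 4,4,4-trifluoro-1-{2-[4-(tert-butyldimethylsilyloxy)-3-methoxybenzyloxy]-4,6-bis(tert-butyldimethylsilyloxy)-5-(3-methylbut-2-enyl)phenyl}butane-1,3-dione (not isolated) | O=C(CC(=O)C(F)(F)F)c1c(OCc2ccc(O[Si](C)(C)C(C)(C)C)c(OC)c2)cc(O[Si](C)(C)C(C)(C)C)c(CC=C(C)C)c1O[Si](C)(C)C(C)(C)C | intermediate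
13 | 2-diazo-1-{2-[4-(tert-butyldimethylsilyloxy)-3-methoxybenzyloxy]-4,6-bis(tert-butyldimethylsilyloxy)-5-(3-methylbut-2-enyl)phenyl}ethanone | [N-]=[N+]=CC(=O)c1c(OCc2ccc(O[Si](C)(C)C(C)(C)C)c(OC)c2)cc(O[Si](C)(C)C(C)(C)C)c(CC=C(C)C)c1O[Si](C)(C)C(C)(C)C | intermediate
14 | (2S)-5,7-bis(tert-butyldimethylsilyloxy)-2-[4-(tert-butyldimethylsilyloxy)-3-methoxyphenyl]-6-(3-methylbut-2-enyl)-2,3-dihydrochromen-4-one | COc1cc([C@H]2Oc3cc(O[Si](C)(C)C(C)(C)C)c(CC=C(C)C)c(O[Si](C)(C)C(C)(C)C)c3C(=O)C2)ccc1O[Si](C)(C)C(C)(C)C | intermediate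
15 | (2S)-5,7-bis(tert-butyldimethylsilyloxy)-2-[4-(tert-butyldimethylsilyloxy)-3-methoxyphenyl]-6-(3-methylbut-2-enyl)-4-(trimethylsilyloxy)-2H-chromene | COc1cc([C@H]2Oc3cc(O[Si](C)(C)C(C)(C)C)c(CC=C(C)C)c(O[Si](C)(C)C(C)(C)C)c3C(O[Si](C)(C)C)=C2)ccc1O[Si](C)(C)C(C)(C)C | intermediate
16 | (2R,3R,4R)-3,4-epoxy-4-(trimethylsilyloxy) derivative of 15 in flavan numbering, epoxide oxygen trans to the C2 aryl group (not isolated) | COc1cc([C@H]2Oc3cc(O[Si](C)(C)C(C)(C)C)c(CC=C(C)C)c(O[Si](C)(C)C(C)(C)C)c3[C@]4(O[Si](C)(C)C)O[C@H]24)ccc1O[Si](C)(C)C(C)(C)C | intermediate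
17 | (2R,3R)-3-hydroxy-5,7-bis(tert-butyldimethylsilyloxy)-2-[4-(tert-butyldimethylsilyloxy)-3-methoxyphenyl]-6-(3-methylbut-2-enyl)-2,3-dihydrochromen-4-one (2,3-trans) | COc1cc([C@H]2Oc3cc(O[Si](C)(C)C(C)(C)C)c(CC=C(C)C)c(O[Si](C)(C)C(C)(C)C)c3C(=O)[C@@H]2O)ccc1O[Si](C)(C)C(C)(C)C | intermediate
18 | (2R,3R)-3,5,7-trihydroxy-2-(4-hydroxy-3-methoxyphenyl)-6-(3-methylbut-2-enyl)-2,3-dihydrochromen-4-one (2,3-trans) | COc1cc([C@H]2Oc3cc(O)c(CC=C(C)C)c(O)c3C(=O)[C@@H]2O)ccc1O | target

Total step count: 11
Longest linear sequence: 9 steps (steps 1, 2, 3, 6, 7, 8, 9, 10, 11). Steps 4 and 5 form the short ring B branch.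

Steps most likely to fail

Step 8.
- **What may go wrong:** The carbenoid may be intercepted by the O1 lone pair, with ylide formation and then benzyl migration. It may abstract hydride without closing the C–C bond. It may also discriminate poorly between the two enantiotopic hydrogens. Enantiomeric purity is to be assayed at 14 and, if needed, raised by crystallisation at 17.
- **Fallback, from 7 back to 14:** C2 is set by asymmetric conjugate arylation instead.
  - Heating 7 with N,N-dimethylformamide dimethyl acetal in toluene should give the enaminone (E)-3-(dimethylamino)-1-[2-hydroxy-4,6-bis(tert-butyldimethylsilyloxy)-5-(3-methylbut-2-enyl)phenyl]prop-2-en-1-one F1.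
  - Mild acid (PPTS, CH2Cl2) closes F1 to 5,7-bis(tert-butyldimethylsilyloxy)-6-(3-methylbut-2-enyl)chromen-4-one F2.
  - Enantioselective 1,4-addition of commercial 4-(tert-butyldimethylsilyloxy)-3-methoxyphenylboronic acid then gives 14. The catalyst is [RhCl(C2H4)2]2 (monovalent rhodium) with a chiral diene ligand of the appropriate hand in toluene and aqueous K3PO4. This is a known entry to 2-arylchroman-4-ones.

Step 10.
- **What may go wrong:** Oxygen transfer to the prenyl alkene may compete with oxidation of the enol silane. Approach syn to the C2 aryl group may erode the trans selectivity.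
- **Fallback, from 15 back to 17:** Oxygen-atom transfer is replaced by C–O bond formation with an electrophile that leaves isolated alkenes alone at low temperature.
  - Treating 15 with 2,2,6,6-tetramethyl-1-oxopiperidinium tetrafluoroborate (CH2Cl2, −78 °C) should aminoxylate C3 anti to the aryl group. The product is (2R,3R)-5,7-bis(tert-butyldimethylsilyloxy)-2-[4-(tert-butyldimethylsilyloxy)-3-methoxyphenyl]-6-(3-methylbut-2-enyl)-3-(2,2,6,6-tetramethylpiperidin-1-yloxy)-2,3-dihydrochromen-4-one F3.
  - Reductive N–O cleavage of F3 with Zn in AcOH–THF delivers 17.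

Step 9.
- **What may go wrong:** The enolate may expel the O1 phenoxide (E1cB opening of ring C) before it is silylated. Peri crowding by the O5 silyl ether may also slow the trapping. Migration of the O5 silyl group to the enolate oxygen would be harmless, because every silyl group is removed at the end.
- **Fallback, from 14 back to 18:** No enolate is generated at all.
  - Soft enolisation with TBSOTf and Et3N (CH2Cl2, −78 to 0 °C) proceeds by deprotonation of the O-silylated ketone. It gives (2S)-4,5,7-tris(tert-butyldimethylsilyloxy)-2-[4-(tert-butyldimethylsilyloxy)-3-methoxyphenyl]-6-(3-methylbut-2-enyl)-2H-chromene F4.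
  - One equivalent of dimethyldioxirane at −78 °C forms the trans-configured 3,4-epoxy-4-(tert-butyldimethylsilyloxy) derivative F5.
  - On warming, F5 rearranges by silyl shift to (2R,3R)-3,5,7-tris(tert-butyldimethylsilyloxy)-2-[4-(tert-butyldimethylsilyloxy)-3-methoxyphenyl]-6-(3-methylbut-2-enyl)-2,3-dihydrochromen-4-one F6.
  - Prolonged treatment of F6 with Et3N·3HF removes all four silyl groups and gives 18.

Further compounds
F1 | step 8 | (E)-3-(dimethylamino)-1-[2-hydroxy-4,6-bis(tert-butyldimethylsilyloxy)-5-(3-methylbut-2-enyl)phenyl]prop-2-en-1-one | CN(C)/C=C/C(=O)c1c(O)cc(O[Si](C)(C)C(C)(C)C)c(CC=C(C)C)c1O[Si](C)(C)C(C)(C)C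
F2 | step 8 | 5,7-bis(tert-butyldimethylsilyloxy)-6-(3-methylbut-2-enyl)chromen-4-one | O=c1ccoc2cc(O[Si](C)(C)C(C)(C)C)c(CC=C(C)C)c(O[Si](C)(C)C(C)(C)C)c12
F3 | step 10 | (2R,3R)-5,7-bis(tert-butyldimethylsilyloxy)-2-[4-(tert-butyldimethylsilyloxy)-3-methoxyphenyl]-6-(3-methylbut-2-enyl)-3-(2,2,6,6-tetramethylpiperidin-1-yloxy)-2,3-dihydrochromen-4-one | COc1cc([C@H]2Oc3cc(O[Si](C)(C)C(C)(C)C)c(CC=C(C)C)c(O[Si](C)(C)C(C)(C)C)c3C(=O)[C@@H]2ON4C(C)(C)CCCC4(C)C)ccc1O[Si](C)(C)C(C)(C)C
F4 | step 9 | (2S)-4,5,7-tris(tert-butyldimethylsilyloxy)-2-[4-(tert-butyldimethylsilyloxy)-3-methoxyphenyl]-6-(3-methylbut-2-enyl)-2H-chromene | COc1cc([C@H]2Oc3cc(O[Si](C)(C)C(C)(C)C)c(CC=C(C)C)c(O[Si](C)(C)C(C)(C)C)c3C(O[Si](C)(C)C(C)(C)C)=C2)ccc1O[Si](C)(C)C(C)(C)C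
F5 | step 9 | (2R,3R,4R)-3,4-epoxy-4-(tert-butyldimethylsilyloxy) derivative of F4 in flavan numbering, epoxide oxygen trans to the C2 aryl group | COc1cc([C@H]2Oc3cc(O[Si](C)(C)C(C)(C)C)c(CC=C(C)C)c(O[Si](C)(C)C(C)(C)C)c3[C@]4(O[Si](C)(C)C(C)(C)C)O[C@H]24)ccc1O[Si](C)(C)C(C)(C)C
F6 | step 9 | (2R,3R)-3,5,7-tris(tert-butyldimethylsilyloxy)-2-[4-(tert-butyldimethylsilyloxy)-3-methoxyphenyl]-6-(3-methylbut-2-enyl)-2,3-dihydrochromen-4-one | COc1cc([C@H]2Oc3cc(O[Si](C)(C)C(C)(C)C)c(CC=C(C)C)c(O[Si](C)(C)C(C)(C)C)c3C(=O)[C@@H]2O[Si](C)(C)C(C)(C)C)ccc1O[Si](C)(C)C(C)(C)C
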